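**Retrosynthetic overview**
- Feature: read from the C4a–C8a edge, ring A is C5(OH)–C6(OMe)–C7(OMe)–C8(H). This is the C1(=O)–C2(OMe)=C3(OMe)–C4(H) perimeter of a 2,3-dimethoxycyclobutenone. The C4a=C8a edge is the C5=C6 enol-ether alkene of a 2-aryl-2,3-dihydropyran-4-one (ring C).
- Disconnections: C8–C8a (Stille coupling, tin on C8a, chlorine on cyclobutenone C4) and C4a–C5 (4π opening to a dienylketene, then 6π closure). Ring A is made last and arrives with the 5-OH free and both methyl ethers in place.
- Ring C and the only stereocentre, C2 (S), come first, from a catalytic asymmetric hetero-Diels–Alder reaction of 3,4-dimethoxybenzaldehyde (ring B, bought) with Danishefsky's diene.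
- Tin reaches C6 of the pyranone through an anomeric sulfone carbanion (thiol addition/reduction, S-oxidation, stannylation with loss of sulfinate, allylic oxidation). Direct vinylic metalation with alkyllithium bases would compete with the benzylic C2–H and the veratryl C–H bonds.
- The chlorocyclobutenone comes from dimethyl squarate by 1,2-reduction and acid-free chlorination. Ring order: B (bought), C (step 1), A (step 8).

Key step: step 8

Assumption: by analogy with simple aromatic aldehydes, the (S)-BINOL/Ti(IV) catalyst is taken to deliver the diene to the Si face of the aldehyde; should the sense prove opposite, (R)-BINOL is used and nothing else changes.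

Step 1
Reactants: 1 3,4-dimethoxybenzaldehyde; 2 Danishefsky's diene
Product: 4 (S)-2-(3,4-dimethoxyphenyl)-2,3-dihydro-4H-pyran-4-one, via silyl aldol adduct 3 (not isolated)
Conditions: (S)-BINOL (20 mol %), Ti(Oi-Pr)4 (10 mol %), 4 Å MS, Et2O, −20 °C → rt; then TFA (cat.), CH2Cl2, 0 °C; ee checked by chiral HPLC, recrystallisation if needed
Reagents that add atoms: none
Why: Catalytic asymmetric hetero-Diels–Alder reaction in its stepwise Mukaiyama-aldol/cyclisation form: the BINOL–Ti(IV) Lewis acid should expose the Si face of the bound aldehyde to the diene terminus and so set C2 as S in 3, and acid then closes ring C by 6-endo oxa-Michael addition and loss of methanol without touching the C2–O bond.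

Step 2
Reactants: 4 (S)-2-(3,4-dimethoxyphenyl)-2,3-dihydro-4H-pyran-4-one
Product: 6 (2S,4R,6R)-2-(3,4-dimethoxyphenyl)-6-(phenylsulfanyl)tetrahydro-2H-pyran-4-ol, via thio ketone 5 (not isolated)
Conditions: PhSH (1.1 equiv), Et3N (5 mol %), CH2Cl2, 0 °C; then MeOH, NaBH4, −40 °C
Reagents that add atoms: thiophenol, Sc1ccccc1
Why: Base-catalysed thia-Michael addition puts sulfur on C6 axially (stereoelectronic attack trans to the equatorial aryl group, reinforced by the anomeric effect), and the borohydride 1,2-reduction in the same flask drains the reversible addition by removing the ketone, hydride arriving equatorially because the axial sulfanyl group blocks the other face; the new C4 and C6 centres are erased in steps 4 and 5, so their ratio does not matter, and C2 is not involved.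

Step 3
Reactants: 6 (2S,4R,6R)-2-(3,4-dimethoxyphenyl)-6-(phenylsulfanyl)tetrahydro-2H-pyran-4-ol
Product: 7 (2S,4R,6R)-2-(3,4-dimethoxyphenyl)-6-(phenylsulfonyl)tetrahydro-2H-pyran-4-ol
Conditions: mCPBA (2.2 equiv), CH2Cl2, 0 °C; aq. Na2S2O3/NaHCO3 wash
Reagents that add atoms: mCPBA, O=C(OO)c1cccc(Cl)c1
Why: Peracid oxidation of a sulfide to the sulfone, routine for thioglycoside-type O,S-acetals, is far faster than any attack on the secondary alcohol or the dimethoxyarene at 0 °C and leaves all three stereocentres as they are.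

Step 4
Reactants: 7 (2S,4R,6R)-2-(3,4-dimethoxyphenyl)-6-(phenylsulfonyl)tetrahydro-2H-pyran-4-ol
Product: 10 (2S,4R)-2-(3,4-dimethoxyphenyl)-6-(tributylstannyl)-3,4-dihydro-2H-pyran-4-ol, via dilithio sulfone 8 (not isolated), via stannyl sulfone 9 (not isolated)
Conditions: LDA (2.2 equiv), THF, −78 °C; Bu3SnCl, −78 °C → rt; aq. work-up; crude, i-Pr2NEt, CHCl3, 60 °C; Et3N-deactivated silica
Reagents that add atoms: tributyltin chloride, CCCC[Sn](Cl)(CCCC)CCCC
Why: Anomeric sulfone carbanion chemistry: LDA removes only the O–H and the sulfonyl-acidified C6–H (the benzylic C2–H and the aryl C–H bonds are far beyond its reach at −78 °C, so C2 cannot epimerise), the carbanion is stannylated on carbon, and oxygen-assisted loss of sulfinate together with a C5 proton, the only β-hydrogen site, gives the α-stannyl enol ether, as known for 2-sulfonyl tetrahydropyrans.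

Step 5
Reactants: 10 (2S,4R)-2-(3,4-dimethoxyphenyl)-6-(tributylstannyl)-3,4-dihydro-2H-pyran-4-ol
Product: 11 (S)-2-(3,4-dimethoxyphenyl)-6-(tributylstannyl)-2,3-dihydro-4H-pyran-4-one
Conditions: TPAP (5 mol %), NMO (1.5 equiv), 4 Å MS, CH2Cl2, rt
Reagents that add atoms: none
Why: Ley–Griffith oxidation (catalytic perruthenate, NMO) turns the allylic alcohol into the enone under neutral, non-acidic conditions that spare the acid-sensitive alkenyl C–Sn bond and the C2 centre, and it removes the C4 stereocentre.

Step 6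
Reactants: 12 dimethyl squarate
Product: 13 4-hydroxy-2,3-dimethoxycyclobut-2-en-1-one (racemic)
Conditions: LiAlH(Ot-Bu)3 (1.05 equiv), THF, −78 → −20 °C; cold pH 7 buffer
Reagents that add atoms: none
Why: Chemoselective 1,2-reduction of one squarate carbonyl by a bulky, mild aluminium hydride stops at the 4-hydroxycyclobutenone because the remaining carbonyl is a deactivated vinylogous ester, and the cold neutral quench avoids acid-triggered loss of methanol; the product is racemic, which is irrelevant since this carbon becomes aromatic C8.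

Step 7
Reactants: 13 4-hydroxy-2,3-dimethoxycyclobut-2-en-1-one
Product: 15 4-chloro-2,3-dimethoxycyclobut-2-en-1-one (racemic), via chlorosulfite 14 (not isolated)
Conditions: SOCl2 (1.1 equiv), pyridine (1.15 equiv), Et2O, −20 → 0 °C; cold filtration through a short plug, used at once
Reagents that add atoms: thionyl chloride, O=S(Cl)Cl
Why: Chlorodehydroxylation through the chlorosulfite (SOCl2/pyridine), a known way from squarate-derived 4-hydroxycyclobutenones to 4-chlorocyclobutenones: pyridine takes up HCl so that the acid-labile bis(enol ether) survives, and chloride displaces the chlorosulfite at the unhindered C4.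

Step 8
Reactants: 11 (S)-2-(3,4-dimethoxyphenyl)-6-(tributylstannyl)-2,3-dihydro-4H-pyran-4-one; 15 4-chloro-2,3-dimethoxycyclobut-2-en-1-one
Product: 19 (2S)-2-(3,4-dimethoxyphenyl)-5-hydroxy-6,7-dimethoxy-2,3-dihydro-4H-chromen-4-one, via alkenylcyclobutenone 16 (not isolated), via dienylketene 17 (not isolated), via cyclohexadienone 18 (not isolated)
Conditions: 15 (1.3 equiv, fresh), Pd2(dba)3·CHCl3 (2.5 mol %), P(2-furyl)3 (10 mol %), CuI (10 mol %), degassed dioxane, 50 °C; then 100 °C; MeCN/hexane partition, chromatography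
Reagents that add atoms: none
Why: Pd(0) ionises the allylic, α-keto C4–Cl bond of 15 to an η3-oxocyclobutenyl palladium chloride, C6 of 11 (future C8a) passes from tin to palladium (helped by the weakly bound furylphosphine and Cu(I), the usual remedies for acyl-conjugated stannanes), and reductive elimination at the CH terminus forms C8–C8a in 16. On heating, 16 undergoes reversible conrotatory 4π opening of its C1–C4 bond; the isomer with the pyranyl group turned outward can only re-close, whereas the inward isomer 17 holds C4a within reach of the ketene carbon. Ring A closes by thermal disrotatory 6π electrocyclisation (C4a–C5), favoured because C4a is the nucleophilic β-carbon of the ring-C enol ether and C5 the electrophilic ketene carbon, and dienone 18 tautomerises irreversibly to the phenol chelated to the C4 carbonyl. The closest known reaction type is the Stille coupling of 4-chlorocyclobutenones with alkenyl- and heteroarylstannanes followed by thermal rearrangement to phenols, a relative of the Danheiser benzannulation and the Moore rearrangement. No lasting stereocentre is made: the centres at C8 in 16 and at C4a in 18 vanish on aromatisation, and C2 only looks on under neutral, base-free conditions. Two selectivities are needed: bond formation at the unsubstituted allyl terminus and not at the methoxy-bearing C2 (which would end in the 7,8-dimethoxy pattern), secured by the crowded, donor-substituted nature of that terminus, and coupling faster than thermal opening or ionisation of 15, secured by coupling at 50 °C before the temperature is raised.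

**Compound list**
1 | 3,4-dimethoxybenzaldehyde | COc1ccc(C=O)cc1OC | starting material
2 | Danishefsky's diene, (E)-1-methoxy-3-(trimethylsilyloxy)buta-1,3-diene | CO/C=C/C(=C)O[Si](C)(C)C | starting material
3 | (1E,5S)-5-(3,4-dimethoxyphenyl)-1-methoxy-5-(trimethylsilyloxy)pent-1-en-3-one | COc1ccc([C@@H](O[Si](C)(C)C)CC(=O)/C=C/OC)cc1OC | intermediate
4 | (S)-2-(3,4-dimethoxyphenyl)-2,3-dihydro-4H-pyran-4-one | COc1ccc([C@@H]2CC(=O)C=CO2)cc1OC | intermediate
5 | (2S,6R)-2-(3,4-dimethoxyphenyl)-6-(phenylsulfanyl)tetrahydro-4H-pyran-4-one (2,6-trans) | COc1ccc([C@@H]2CC(=O)C[C@@H](Sc3ccccc3)O2)cc1OC | intermediate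
6 | (2S,4R,6R)-2-(3,4-dimethoxyphenyl)-6-(phenylsulfanyl)tetrahydro-2H-pyran-4-ol | COc1ccc([C@@H]2C[C@@H](O)C[C@@H](Sc3ccccc3)O2)cc1OC | intermediate
7 | (2S,4R,6R)-2-(3,4-dimethoxyphenyl)-6-(phenylsulfonyl)tetrahydro-2H-pyran-4-ol | COc1ccc([C@@H]2C[C@@H](O)C[C@@H](S(=O)(=O)c3ccccc3)O2)cc1OC | intermediate
8 | O,C6-dilithio derivative of 7 | COc1ccc([C@@H]2C[C@@H](O[Li])CC([Li])(S(=O)(=O)c3ccccc3)O2)cc1OC | intermediate
9 | (2S,4R)-2-(3,4-dimethoxyphenyl)-6-(phenylsulfonyl)-6-(tributylstannyl)tetrahydro-2H-pyran-4-ol (C6 undefined) | COc1ccc([C@@H]2C[C@@H](O)CC([Sn](CCCC)(CCCC)CCCC)(S(=O)(=O)c3ccccc3)O2)cc1OC | intermediate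
10 | (2S,4R)-2-(3,4-dimethoxyphenyl)-6-(tributylstannyl)-3,4-dihydro-2H-pyran-4-ol | COc1ccc([C@@H]2C[C@@H](O)C=C([Sn](CCCC)(CCCC)CCCC)O2)cc1OC | intermediate
11 | (S)-2-(3,4-dimethoxyphenyl)-6-(tributylstannyl)-2,3-dihydro-4H-pyran-4-one | COc1ccc([C@@H]2CC(=O)C=C([Sn](CCCC)(CCCC)CCCC)O2)cc1OC | intermediate
12 | dimethyl squarate | COC1=C(OC)C(=O)C1=O | starting material
13 | 4-hydroxy-2,3-dimethoxycyclobut-2-en-1-one (racemic) | COC1=C(OC)C(O)C1=O | intermediate
14 | 2,3-dimethoxy-4-oxocyclobut-2-en-1-yl chlorosulfite | COC1=C(OC)C(OS(=O)Cl)C1=O | intermediate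
15 | 4-chloro-2,3-dimethoxycyclobut-2-en-1-one (racemic) | COC1=C(OC)C(Cl)C1=O | intermediate
16 | 4-[(2S)-2-(3,4-dimethoxyphenyl)-4-oxo-3,4-dihydro-2H-pyran-6-yl]-2,3-dimethoxycyclobut-2-en-1-one (both epimers at the ring CH) | COc1ccc([C@@H]2CC(=O)C=C(C3C(=O)C(OC)=C3OC)O2)cc1OC | intermediate
17 | 4-[(2S)-2-(3,4-dimethoxyphenyl)-4-oxo-3,4-dihydro-2H-pyran-6-yl]-2,3-dimethoxybuta-1,3-dien-1-one, pyranyl group cis to the ketene-bearing carbon | COc1ccc([C@@H]2CC(=O)C=C(/C=C(OC)\C(OC)=C=O)O2)cc1OC | intermediate
18 | (2S)-2-(3,4-dimethoxyphenyl)-6,7-dimethoxy-2,3-dihydro-4H-chromene-4,5(4aH)-dione (C4a undefined) | COc1ccc([C@@H]2CC(=O)C3C(=O)C(OC)=C(OC)C=C3O2)cc1OC | intermediate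
19 | (2S)-5-hydroxy-6,7,3',4'-tetramethoxyflavanone | COc1ccc([C@@H]2CC(=O)c3c(cc(OC)c(OC)c3O)O2)cc1OC | target

**Step count:** 8 steps in total. The longest linear sequence is 6 steps (1, 2, 3, 4, 5, 8).

**Steps most likely to fail**

1. Step 8.
 - Risk: tin-to-palladium transfer from the acyl-conjugated, push–pull stannane may be sluggish. Protodestannylation, ionisation or thermal opening of the chloride, and bond formation at the methoxy-bearing allyl terminus would then gain ground.
 - Fallback, from 10 back to 19: the carbonyl is left out until ring A exists. Alcohol 10 is silylated (TBSCl, imidazole, DMF) to the TBS ether F1, an electron-rich 6-stannyl dihydropyran of the stannyl-glycal class, whose Stille reactivity is well established.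
 - Coupling with 15 under the palladium conditions of step 8 should give the alkenylcyclobutenone F2. On heating it passes through the dienylketene F3 and the cyclohexadienone F4 to the 4-silyloxychroman-5-ol F5.
 - Buffered fluoride (TBAF/AcOH, THF) frees the flavan-4,5-diol F6, and MnO2 oxidation of its benzylic alcohol installs the C4 ketone of 19.

2. Step 7.
 - Risk: the activated carbinol, or the chloride itself, may ionise to the methoxy-stabilised cyclobutenyl cation. Chloride return at the wrong allyl terminus and demethylative collapse of the ring to the dione level would follow, with further losses on handling.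
 - Fallback, from 13 back to 16: no carbon–chlorine bond is made. Acetylation (Ac2O, pyridine, cat. DMAP, CH2Cl2, 0 °C) gives the storable 4-acetoxycyclobutenone F7.
 - F7 enters a Stille coupling of the allylic-acetate type with 11 (Pd2(dba)3, LiCl, DMF, rt to 50 °C) through the same η3-oxocyclobutenyl palladium species. The resulting 16 is heated on to 19 as in step 8.

3. Step 4.
 - Risk: carbon-stannylation of the hindered dianion may be incomplete, and reprotonation or protodestannylation may occur during the sulfinate-elimination stage.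
 - Fallback, from 4 back to 11 (it also bypasses steps 2 and 3): Luche reduction (NaBH4, CeCl3·7H2O, MeOH, −78 °C) gives the cis allylic alcohol F8. TIPSOTf/2,6-lutidine then gives the TIPS ether F9.
 - Brief vinylic metalation with n-BuLi/KOt-Bu (THF, −78 °C), the variant that tolerates benzylic ethers in glycals, gives the 6-potassio dihydropyran F10. It is quenched with Bu3SnCl to the 6-stannyl TIPS ether F11.
 - TBAF releases the stannyl alcohol F12, and TPAP/NMO oxidation leads to 11.
 - This path is only the reserve, because metalation at the benzylic C2–H or on the veratryl ring may compete. The enantiomeric purity of 11 would have to be rechecked.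

Further compounds
F1 | step 8 | (2S,4R)-4-(tert-butyldimethylsilyloxy)-2-(3,4-dimethoxyphenyl)-6-(tributylstannyl)-3,4-dihydro-2H-pyran | COc1ccc([C@@H]2C[C@@H](O[Si](C)(C)C(C)(C)C)C=C([Sn](CCCC)(CCCC)CCCC)O2)cc1OC
F2 | step 8 | 4-[(2S,4R)-4-(tert-butyldimethylsilyloxy)-2-(3,4-dimethoxyphenyl)-3,4-dihydro-2H-pyran-6-yl]-2,3-dimethoxycyclobut-2-en-1-one | COc1ccc([C@@H]2C[C@@H](O[Si](C)(C)C(C)(C)C)C=C(C3C(=O)C(OC)=C3OC)O2)cc1OC
F3 | step 8 | 4-[(2S,4R)-4-(tert-butyldimethylsilyloxy)-2-(3,4-dimethoxyphenyl)-3,4-dihydro-2H-pyran-6-yl]-2,3-dimethoxybuta-1,3-dien-1-one | COc1ccc([C@@H]2C[C@@H](O[Si](C)(C)C(C)(C)C)C=C(/C=C(OC)\C(OC)=C=O)O2)cc1OC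
F4 | step 8 | (2S,4R)-4-(tert-butyldimethylsilyloxy)-2-(3,4-dimethoxyphenyl)-6,7-dimethoxy-2,3,4,4a-tetrahydro-5H-chromen-5-one | COc1ccc([C@@H]2C[C@@H](O[Si](C)(C)C(C)(C)C)C3C(=O)C(OC)=C(OC)C=C3O2)cc1OC
F5 | step 8 | (2S,4R)-4-(tert-butyldimethylsilyloxy)-2-(3,4-dimethoxyphenyl)-6,7-dimethoxychroman-5-ol | COc1ccc([C@@H]2C[C@@H](O[Si](C)(C)C(C)(C)C)c3c(cc(OC)c(OC)c3O)O2)cc1OC
F6 | step 8 | (2S,4R)-2-(3,4-dimethoxyphenyl)-6,7-dimethoxychromane-4,5-diol | COc1ccc([C@@H]2C[C@@H](O)c3c(cc(OC)c(OC)c3O)O2)cc1OC
F7 | step 7 | 2,3-dimethoxy-4-oxocyclobut-2-en-1-yl acetate (racemic) | CC(=O)OC1C(=O)C(OC)=C1OC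
F8 | step 4 | (2S,4S)-2-(3,4-dimethoxyphenyl)-3,4-dihydro-2H-pyran-4-ol | COc1ccc([C@@H]2C[C@H](O)C=CO2)cc1OC
F9 | step 4 | (2S,4S)-2-(3,4-dimethoxyphenyl)-4-(triisopropylsilyloxy)-3,4-dihydro-2H-pyran | COc1ccc([C@@H]2C[C@H](O[Si](C(C)C)(C(C)C)C(C)C)C=CO2)cc1OC
F10 | step 4 | 6-potassio derivative of F9 | COc1ccc([C@@H]2C[C@H](O[Si](C(C)C)(C(C)C)C(C)C)C=C([K])O2)cc1OC
F11 | step 4 | (2S,4S)-2-(3,4-dimethoxyphenyl)-6-(tributylstannyl)-4-(triisopropylsilyloxy)-3,4-dihydro-2H-pyran | COc1ccc([C@@H]2C[C@H](O[Si](C(C)C)(C(C)C)C(C)C)C=C([Sn](CCCC)(CCCC)CCCC)O2)cc1OC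
F12 | step 4 | (2S,4S)-2-(3,4-dimethoxyphenyl)-6-(tributylstannyl)-3,4-dihydro-2H-pyran-4-ol | COc1ccc([C@@H]2C[C@H](O)C=C([Sn](CCCC)(CCCC)CCCC)O2)cc1OC
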